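## Retrosynthetic overview

1. The target is reached by oxidative excision (as CO2) of a C3 hydroxymethyl group from a 3-(hydroxymethyl)chromanol, which comes from reductive opening of a ring-fused 2-isoxazoline (a masked aldol).
2. The pyranone ring and the C3–C4 bond form in one event, an intramolecular nitrile oxide–olefin [3+2] cycloaddition of an ortho nitrile oxide onto the vinyl group of an aryl nerolidyl ether.
3. The aryl tertiary-alkyl ether comes from SNAr of the alkoxide of (3S,6E)-nerolidol on methyl 4-fluoro-3-formylbenzoate; the carbinol C–O bond is never broken, so nerolidol's C3 becomes C2 of the chromanone (S to S) and the E-olefin is bought with it.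
4. Ring order: the benzene ring is bought; the dihydropyranone ring closes in the cycloaddition (with a temporary fused isoxazoline); the isoxazoline is then opened and its extra carbon removed.

Assumption: natural (+)-(3S,6E)-nerolidol (cabreuva-oil grade) is bought as the single enantiomer, and its ee sets the ee of the product.

The centres at C3a/C3/C4 in compounds 8–16 are transient, are carried as mixtures, and are left unspecified in the SMILES.

## Route

Step 1
Reactants: 1 (3S,6E)-nerolidol; 2 methyl 4-fluoro-3-formylbenzoate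
Product: 4 methyl 3-formyl-4-{[(3S,6E)-3,7,11-trimethyldodeca-1,6,10-trien-3-yl]oxy}benzoate, via potassium alkoxide 3 (not isolated)
Conditions: 1 (1.1 eq), KHMDS (1.05 eq), THF, −78 → 0 °C; then add to 2, THF, −40 → 0 °C; Et3N-deactivated silica
Reagents that add atoms: none
Why: SNAr (addition–elimination through a Meisenheimer complex) on a fluoride activated by ortho-CHO and para-CO2Me; the carbinol C–O bond of nerolidol is never broken, so its (S) centre is carried over with retention.

Step 2
Reactants: 4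
Product: 8 methyl (4S)-4-[(3E)-4,8-dimethylnona-3,7-dien-1-yl]-4-methyl-3a,4-dihydro-3H-chromeno[4,3-c]isoxazole-8-carboxylate, via aldoxime 5 (not isolated), via hydroximoyl chloride 6 (not isolated), via nitrile oxide 7 (not isolated)
Conditions: NH2OH·HCl (1.05 eq), NaHCO3, THF/H2O, rt; then CH2Cl2, aq. NaOCl (1.5 eq), 0 °C → rt, same flask
Reagents that add atoms: hydroxylamine hydrochloride, Cl.NO
Why: Oxime formation and hypochlorite dehydrogenation give an aryl nitrile oxide that undergoes intramolecular nitrile oxide–olefin [3+2] cycloaddition (INOC) onto the vinyl group, closing the pyran ring and the C3–C4 bond at or below room temperature; the quaternary centre is a spectator and the new C3a centre (both epimers accepted) is erased later.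

Step 3
Reactants: 8
Product: 10 (4S)-4-[(3E)-4,8-dimethylnona-3,7-dien-1-yl]-4-methyl-3a,4-dihydro-3H-chromeno[4,3-c]isoxazole-8-carboxylic acid, via lithium carboxylate 9 (not isolated)
Conditions: LiOH·H2O (3 eq), THF/MeOH/H2O, 40 °C; then 1 M HCl to pH 3
Reagents that add atoms: lithium hydroxide, [Li+].[OH-]
Why: BAc2 saponification, placed here because the isoxazoline is inert to hydroxide whereas the later chromanone could racemise by base-induced retro-oxa-Michael ring opening.

Step 4
Reactants: 10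
Product: 13 (2S)-2-[(3E)-4,8-dimethylnona-3,7-dien-1-yl]-4-hydroxy-3-(hydroxymethyl)-2-methylchromane-6-carboxylic acid, via hydroxy ketimine 11 (not isolated), via hydroxy ketone 12 (not isolated)
Conditions: Mo(CO)6 (0.6 eq), MeCN/H2O 10:1, 80 °C; Celite filtration; then NaBH4 (3 eq), CeCl3·7H2O, MeOH, −20 → 0 °C
Reagents that add atoms: water, O
Why: Mo(0) reductive N–O cleavage of the 2-isoxazoline and hydrolysis of the N–H ketimine unmask the β-hydroxy ketone, which is reduced at once (Luche) so the enolisable, dehydration-prone aldol is never handled; C2 is untouched and the C3/C4 centres are transient.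

Step 5
Reactants: 13
Product: 15 (2S)-2-[(3E)-4,8-dimethylnona-3,7-dien-1-yl]-4-hydroxy-2-methylchromane-3,6-dicarboxylic acid, via hydroxy aldehyde 14 (not isolated)
Conditions: TEMPO (0.2 eq), PhI(OAc)2 (2.2 eq), MeCN/H2O 1:1, 0 °C → rt
Reagents that add atoms: water, O
Why: TEMPO/BAIB (oxoammonium) oxidation selects the unhindered primary alcohol over the secondary benzylic one and takes it through the aldehyde hydrate to the acid; with C4 held at the alcohol level no enolisable β-keto aldehyde can form.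

Step 6
Reactants: 15
Product: 17 (2S)-2-[(3E)-4,8-dimethylnona-3,7-dien-1-yl]-2-methyl-4-oxochromane-6-carboxylic acid, via keto diacid 16 (not isolated)
Conditions: IBX (1.5 eq), DMSO, rt → 45 °C
Reagents that add atoms: none
Why: IBX oxidation of the benzylic alcohol gives a β-keto acid that decarboxylates through the usual six-membered transition state, removing the extra carbon under neutral conditions; the quaternary C2 blocks any further dehydrogenation and stays (S).

## Compound list

1 | (3S,6E)-3,7,11-trimethyldodeca-1,6,10-trien-3-ol, (+)-(S)-trans-nerolidol | CC(C)=CCC/C(C)=C/CC[C@](C)(O)C=C | starting material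
2 | methyl 4-fluoro-3-formylbenzoate | COC(=O)c1ccc(F)c(C=O)c1 | starting material
3 | potassium (3S,6E)-3,7,11-trimethyldodeca-1,6,10-trien-3-olate (not isolated) | CC(C)=CCC/C(C)=C/CC[C@](C)([O-])C=C.[K+] | intermediate
4 | methyl 3-formyl-4-{[(3S,6E)-3,7,11-trimethyldodeca-1,6,10-trien-3-yl]oxy}benzoate | CC(C)=CCC/C(C)=C/CC[C@](C)(Oc1ccc(C(=O)OC)cc1C=O)C=C | intermediate
5 | methyl 3-[(E)-(hydroxyimino)methyl]-4-{[(3S,6E)-3,7,11-trimethyldodeca-1,6,10-trien-3-yl]oxy}benzoate (not isolated) | CC(C)=CCC/C(C)=C/CC[C@](C)(Oc1ccc(C(=O)OC)cc1/C=N/O)C=C | intermediate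
6 | methyl 3-[chloro(hydroxyimino)methyl]-4-{[(3S,6E)-3,7,11-trimethyldodeca-1,6,10-trien-3-yl]oxy}benzoate (not isolated) | CC(C)=CCC/C(C)=C/CC[C@](C)(Oc1ccc(C(=O)OC)cc1C(Cl)=NO)C=C | intermediate
7 | 5-(methoxycarbonyl)-2-{[(3S,6E)-3,7,11-trimethyldodeca-1,6,10-trien-3-yl]oxy}benzonitrile oxide (not isolated) | CC(C)=CCC/C(C)=C/CC[C@](C)(Oc1ccc(C(=O)OC)cc1C#[N+][O-])C=C | intermediate
8 | methyl (4S)-4-[(3E)-4,8-dimethylnona-3,7-dien-1-yl]-4-methyl-3a,4-dihydro-3H-chromeno[4,3-c]isoxazole-8-carboxylate (C3a epimers) | CC(C)=CCC/C(C)=C/CC[C@@]1(C)C2CON=C2c2cc(C(=O)OC)ccc2O1 | intermediate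
9 | lithium (4S)-4-[(3E)-4,8-dimethylnona-3,7-dien-1-yl]-4-methyl-3a,4-dihydro-3H-chromeno[4,3-c]isoxazole-8-carboxylate (not isolated) | CC(C)=CCC/C(C)=C/CC[C@@]1(C)C2CON=C2c2cc(C(=O)[O-])ccc2O1.[Li+] | intermediate
10 | (4S)-4-[(3E)-4,8-dimethylnona-3,7-dien-1-yl]-4-methyl-3a,4-dihydro-3H-chromeno[4,3-c]isoxazole-8-carboxylic acid | CC(C)=CCC/C(C)=C/CC[C@@]1(C)C2CON=C2c2cc(C(=O)O)ccc2O1 | intermediate
11 | (2S)-2-[(3E)-4,8-dimethylnona-3,7-dien-1-yl]-3-(hydroxymethyl)-4-imino-2-methylchromane-6-carboxylic acid (not isolated) | CC(C)=CCC/C(C)=C/CC[C@@]1(C)C(CO)C(=N)c2cc(C(=O)O)ccc2O1 | intermediate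
12 | (2S)-2-[(3E)-4,8-dimethylnona-3,7-dien-1-yl]-3-(hydroxymethyl)-2-methyl-4-oxochromane-6-carboxylic acid (not isolated) | CC(C)=CCC/C(C)=C/CC[C@@]1(C)C(CO)C(=O)c2cc(C(=O)O)ccc2O1 | intermediate
13 | (2S)-2-[(3E)-4,8-dimethylnona-3,7-dien-1-yl]-4-hydroxy-3-(hydroxymethyl)-2-methylchromane-6-carboxylic acid (C3/C4 diastereomers) | CC(C)=CCC/C(C)=C/CC[C@@]1(C)C(CO)C(O)c2cc(C(=O)O)ccc2O1 | intermediate
14 | (2S)-2-[(3E)-4,8-dimethylnona-3,7-dien-1-yl]-3-formyl-4-hydroxy-2-methylchromane-6-carboxylic acid (not isolated) | CC(C)=CCC/C(C)=C/CC[C@@]1(C)C(C=O)C(O)c2cc(C(=O)O)ccc2O1 | intermediate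
15 | (2S)-2-[(3E)-4,8-dimethylnona-3,7-dien-1-yl]-4-hydroxy-2-methylchromane-3,6-dicarboxylic acid (C3/C4 diastereomers) | CC(C)=CCC/C(C)=C/CC[C@@]1(C)C(C(=O)O)C(O)c2cc(C(=O)O)ccc2O1 | intermediate
16 | (2S)-2-[(3E)-4,8-dimethylnona-3,7-dien-1-yl]-2-methyl-4-oxochromane-3,6-dicarboxylic acid (not isolated) | CC(C)=CCC/C(C)=C/CC[C@@]1(C)C(C(=O)O)C(=O)c2cc(C(=O)O)ccc2O1 | intermediate
17 | (2S)-2-[(3E)-4,8-dimethylnona-3,7-dien-1-yl]-2-methyl-4-oxochromane-6-carboxylic acid | CC(C)=CCC/C(C)=C/CC[C@@]1(C)CC(=O)c2cc(C(=O)O)ccc2O1 | target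

## Step count and risks

Total step count: 6. Longest linear sequence: 6 (from 1).

The three steps most likely to fail are steps 1, 2 and 5.

**Step 1 (SNAr of a hindered tertiary alkoxide beside a free aldehyde).** The alkoxide can add to the aldehyde (hemiacetal, Tishchenko-type hydride transfer) or attack the ester. Product 4 is also a tertiary allylic ether of an electron-poor phenol, so it can ionise or undergo aromatic Claisen rearrangement if warmed or exposed to acid. Fallback: set out from 1 and run the SNAr on methyl 3-bromo-4-fluorobenzoate (COC(=O)c1ccc(F)c(Br)c1; KHMDS, DMF, 18-crown-6, 0 °C → rt), which has no aldehyde, to give methyl 3-bromo-4-{[(3S,6E)-3,7,11-trimethyldodeca-1,6,10-trien-3-yl]oxy}benzoate F1. Br/Mg exchange with i-PrMgCl·LiCl (THF, −40 °C) gives the arylmagnesium chloride F2, DMF converts it to the chloromagnesium hemiaminal alkoxide F3, and aqueous NH4Cl releases aldehyde 4, where the route is rejoined.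

**Step 2 (oxidative nitrile oxide generation beside two electron-rich trisubstituted olefins, on a labile allylic aryl ether).** Hypochlorite may chlorinate the side chain, or the nitrile oxide may dimerise. Fallback: set out from 4 and make the dipole by dehydration instead of oxidation. Pinnick oxidation (NaClO2, NaH2PO4, 2-methyl-2-butene, t-BuOH/H2O) gives 5-(methoxycarbonyl)-2-{[(3S,6E)-3,7,11-trimethyldodeca-1,6,10-trien-3-yl]oxy}benzoic acid F4. Coupling with TBSONH2 (EDC·HCl, CH2Cl2) gives methyl 3-{[(tert-butyldimethylsilyl)oxy]carbamoyl}-4-{[(3S,6E)-3,7,11-trimethyldodeca-1,6,10-trien-3-yl]oxy}benzoate F5. Tf2O/Et3N (CH2Cl2, −40 → 0 °C) dehydrates it to nitrile oxide 7, which cyclises in the same flask to 8, where the route is rejoined.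

**Step 5 (primary-over-benzylic selectivity of the TEMPO oxidation).** If the C4 alcohol is oxidised before the acid is formed, an enolisable β-keto aldehyde results and degrades. Fallback: set out from 10, stop step 4 after the Mo(CO)6 stage and isolate hydroxy ketone 12. Remove the hydroxymethyl carbon without any oxidation by a retro-aldol loss of formaldehyde (cat. K2CO3, MeOH, 0 °C → rt, N2 purge, short contact time, then acidify), arriving directly at 17 (no new compound, F0). This generates the chromanone enolate, so the ee must be checked by chiral HPLC.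

## Further compounds

F1 | step 1 | methyl 3-bromo-4-{[(3S,6E)-3,7,11-trimethyldodeca-1,6,10-trien-3-yl]oxy}benzoate | CC(C)=CCC/C(C)=C/CC[C@](C)(Oc1ccc(C(=O)OC)cc1Br)C=C
F2 | step 1 | chloro[5-(methoxycarbonyl)-2-{[(3S,6E)-3,7,11-trimethyldodeca-1,6,10-trien-3-yl]oxy}phenyl]magnesium | CC(C)=CCC/C(C)=C/CC[C@](C)(Oc1ccc(C(=O)OC)cc1[Mg]Cl)C=C
F3 | step 1 | chloromagnesium (dimethylamino)[5-(methoxycarbonyl)-2-{[(3S,6E)-3,7,11-trimethyldodeca-1,6,10-trien-3-yl]oxy}phenyl]methanolate | CC(C)=CCC/C(C)=C/CC[C@](C)(Oc1ccc(C(=O)OC)cc1C(O[Mg]Cl)N(C)C)C=C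
F4 | step 2 | 5-(methoxycarbonyl)-2-{[(3S,6E)-3,7,11-trimethyldodeca-1,6,10-trien-3-yl]oxy}benzoic acid | CC(C)=CCC/C(C)=C/CC[C@](C)(Oc1ccc(C(=O)OC)cc1C(=O)O)C=C
F5 | step 2 | methyl 3-{[(tert-butyldimethylsilyl)oxy]carbamoyl}-4-{[(3S,6E)-3,7,11-trimethyldodeca-1,6,10-trien-3-yl]oxy}benzoate | CC(C)=CCC/C(C)=C/CC[C@](C)(Oc1ccc(C(=O)OC)cc1C(=O)NO[Si](C)(C)C(C)(C)C)C=C
F0 | step 5 | none | none
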